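All runs come from a simulation for substances that don't exist, noise included.

The pitfall is to think that equal charges give equal yields. In larch the substrate is down to 0% at 1.00 min, yet target stands at 31.5% of the charge with 0.45 equiv of reagent offered, so substrate has a second way out, a loss that does not wait for reagent.

| setting | oak | larch | elm | birch | teal | grey | violet | amber |
|---|---|---|---|---|---|---|---|---|
| substrate | 0.20 mM | 0.20 mM | 0.20 mM | 0.40 mM | 0.20 mM | 0.20 mM | 0.20 mM | 0.20 mM (fed, over 2.0 min) |
| reagent | 0.90 equiv | 0.45 equiv | 0.68 equiv | 0.90 equiv | 0.900 equiv | 0.900 equiv (fed, over 2.0 min) | 0.900 equiv (in portions, 3, over 2.0 min) | 0.900 equiv |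
| temperature | 85 °C | 96 °C | 85 °C | 96 °C | 90 °C | 90 °C | 90 °C |  |
| remark | run made earlier | run made earlier | run made earlier | run made earlier | everything together at the start | all else is in the flask from the start; the feed brings no volume worth counting | first portion at the start, last at 2.0 min | the addition at 60 °C, then warmed to 90 °C; the feed brings no volume worth counting |
| time |  |  |  |  | 2.5 min | 2.5 min | 2.5 min | 2.5 min |

| run | time / min | target / % | substrate / % |
|---|---|---|---|
| oak | 0.200 | 50.7 | 16.4 |
| oak | 0.500 | 58.0 | 1.6 |
| oak | 1.00 | 57.5 | 0.1 |
| oak | 2.50 | 58.1 | 0 |
| larch | 0.417 | 32.2 | 1.0 |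
| larch | 1.00 | 31.5 | 0 |
| larch | 2.00 | 32.8 | 1.5 |
| larch | 3.00 | 31.7 | 0.1 |
| elm | 0.250 | 42.6 | 15.4 |
| elm | 0.500 | 46.1 | 4.2 |
| elm | 1.33 | 47.5 | 0.7 |
| elm | 3.00 | 49.1 | 0.1 |
| birch | 0.833 | 67.8 | 0 |
| birch | 1.50 | 66.1 | 0.4 |
| birch | 2.50 | 64.6 | 0.1 |
| birch | 3.00 | 66.0 | 0.9 |

(each reading ± 1 percentage point)

- a reading or a percentage of target counts all its forms, free or not

1. the best flask by amount of target, in percent of the substrate charged; "all alike" if 1.5 percentage points covers them all (teal / grey / violet / amber / all alike)
2. amount of target at the end, in percent of the substrate charged, teal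
3. amount of target at the end, in percent of the substrate charged, grey
4. amount of target at the end, in percent of the substrate charged, violet
5. amount of target at the end, in percent of the substrate charged, amber

I take both ways as first-order in [substrate]: the target step is pseudo-first-order, with a rate constant proportional to [reagent], counted in equivalents, and the loss has a constant of its own, so the share going to target at any moment is [reagent]/([reagent] + a). Here a is the break-even level. I replace the falling [reagent] by its mean, the charge less half the target formed. In oak that mean is 0.609, so a reads 0.440 at 85 °C. In larch the mean is 0.291, so a reads 0.628 at 96 °C. Interpolating the logarithm gives 0.517 at 90 °C: this is the break-even level of [reagent] at which both ways run equally fast, for 0.20 mM of substrate.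

Solving share and mean together, teal gives 54.8%. In violet all the substrate is there from the start and the reagent comes in portions, and oak's pace, with oak's whole charge of reagent and at its lower temperature, suggests that the substrate is nearly gone before the second portion, 1.00 min later, since oak kept 1.6% at 0.500 min. Violet's first portion of 0.300 then gives 25.2%. By 0.500 min grey's feed has brought 0.225, less than violet's portion, so I put grey below violet. Extended to 60 °C, a falls to 0.195, below its value at 90 °C, and the same solution gives amber 73.2%. I expect less, since substrate left after the feed meets the warm a. Amber is my choice.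

One weak link is the straight mean. Within my two-way picture, summing the share over the substrate consumed gives a logarithmic mean, and redoing a that way gives 0.404 and 0.560, hence 0.469. Teal's mean becomes 0.584 and its target 55.5%, a shift inside the scatter of 1 percentage point.

The forecast said amber, with teal 55.5%, grey 10%, violet 24% and amber 67%, adding that “the loss has the higher activation energy”. The flasks give amber as best, with teal 55.1%, grey 8.52%, violet 24.0% and amber 65.5%.

    substrate + reagent → target (k = 1000 M⁻¹ s⁻¹, Ea = 50.0 kJ mol⁻¹)
    crystals ⇌ target, rate k2*(cs2 - [target]) while solid is left; crystals form when [target] > cs2 (solubility = 0.0190 mM, k = 2.70 s⁻¹)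
    substrate → side product (k = 0.0950 s⁻¹, Ea = 82.0 kJ mol⁻¹)
    (constants at 90 °C)

In amber, substrate goes to target 3.1 times as fast as to side product at 1.23 min, but 0.52 times at 2.50 min. [Reagent] over a gives 2.90 cold, with reagent as at 1.25 min, and 0.473 warm, with reagent as at 2.50 min. Crystals hold 45.6% in teal, counted within its target, which still reads 55.1% at 25.0 min. For the neighbour of amber with 1.50 equiv of reagent, the cold a gives 84.6%; that flask gives 81.5%.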